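The route rests on the C7–C8 disconnection of the ten-membered carbocycle. In the butenolide ring, the C7=C11 alkene carries an allylic oxygen at C13 and sits next to carbinol C8. As its 13-bromide, this unit is an allyl donor with C7 as γ-carbon. One chromium(II) carbonyl allylation of the seco aldehyde 20 closes the carbocycle. Aldehyde 20 already contains the C4–C5 epoxide, the lactone ring and the C10 acetate. The same step creates the C8 alcohol and relays the C6 configuration to C8 through a transient C7 centre. The alkene shifts to C11=C13; allylic bromination and acetate displacement return it and install the C13 acetate.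

Key step: step 13

Remark: germacrane numbering is used (C1 ketone, C4–C5 epoxide, C6 lactone carbinol, C7=C11 butenolide alkene, C8 propionate carbinol, C10 tertiary acetate, C12 lactone carbonyl, C13 CH2OAc, C14 and C15 the methyl groups on C10 and C4), and compound 5, the pivalaldehyde acetal of (S)-lactic acid, is taken as commercially available.

Step 1
Reactants: 1 3-methylbut-2-en-1-ol (prenol)
Product: 2 tert-butyl(dimethyl)(3-methylbut-2-enyloxy)silane
Conditions: TBSCl, imidazole, CH2Cl2, 0 °C to rt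
Reagents that add atoms: tert-butyldimethylsilyl chloride CC(C)(C)[Si](C)(C)Cl
Why: Silyl ether formation (imidazole-promoted silylation) masks the future C6 oxygen for the enolate chemistry and creates no stereocentre.

Step 2
Reactants: 2 tert-butyl(dimethyl)(3-methylbut-2-enyloxy)silane
Product: 3 (E)-4-(tert-butyldimethylsilyloxy)-2-methylbut-2-en-1-ol
Conditions: SeO2 (cat.), t-BuOOH, CH2Cl2, 0 °C to rt
Reagents that add atoms: tert-butyl hydroperoxide CC(C)(C)OO
Why: Riley allylic oxidation (ene reaction, then [2,3]-sigmatropic shift) oxidises the methyl group trans to the chain, which fixes the E alkene that later becomes the trans C4–C5 epoxide.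

Step 3
Reactants: 3 (E)-4-(tert-butyldimethylsilyloxy)-2-methylbut-2-en-1-ol
Product: 4 (E)-1-bromo-4-(tert-butyldimethylsilyloxy)-2-methylbut-2-ene
Conditions: CBr4, PPh3, CH2Cl2, 0 °C
Reagents that add atoms: carbon tetrabromide BrC(Br)(Br)Br
Why: The Appel reaction converts the primary allylic alcohol into the bromide by SN2 at carbon, leaving alkene geometry and silyl ether untouched.

Step 4
Reactants: 5 (2S,5S)-2-tert-butyl-5-methyl-1,3-dioxolan-4-one; 6 1-bromo-3-methylbut-2-ene (prenyl bromide)
Product: 8 (2S,5R)-2-tert-butyl-5-methyl-5-(3-methylbut-2-enyl)-1,3-dioxolan-4-one, via lithium enolate 7 (not isolated)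
Conditions: LDA, THF, −78 °C; then 6, −78 to −30 °C
Reagents that add atoms: none
Why: Diastereoselective enolate alkylation under self-regeneration of the stereocentre: the tert-butyl group of enolate 7 shields one face, so 6 enters trans to it and sets C10 as R.

Step 5
Reactants: 8 (2S,5R)-2-tert-butyl-5-methyl-5-(3-methylbut-2-enyl)-1,3-dioxolan-4-one
Product: 10 (3R)-3-hydroxy-3,6-dimethylhept-5-en-2-one, via tetrahedral lithium alkoxide 9 (not isolated)
Conditions: MeLi (1 equiv), Et2O/THF, −78 °C; then H2O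
Reagents that add atoms: methyllithium [Li]C
Why: Nucleophilic acyl substitution: methyllithium should add only once because tetrahedral alkoxide 9 persists at low temperature and collapses on quenching to the methyl ketone with loss of pivalaldehyde, while quaternary C10 cannot epimerise.

Step 6
Reactants: 10 (3R)-3-hydroxy-3,6-dimethylhept-5-en-2-one; 4 (E)-1-bromo-4-(tert-butyldimethylsilyloxy)-2-methylbut-2-ene
Product: 12 (2E,7R)-1-(tert-butyldimethylsilyloxy)-7-hydroxy-3,7,10-trimethylundeca-2,9-dien-6-one, via dilithium alkoxide-enolate 11 (not isolated)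
Conditions: LDA (2.2 equiv), THF, −78 to −20 °C; then 4, DMPU, −78 to 0 °C; then H2O
Reagents that add atoms: none
Why: Enolate alkylation: the ketone can enolise only toward its methyl group, and the carbon terminus of alkoxide-enolate 11 displaces the allylic bromide of 4 by SN2 to form the C2–C3 bond with retention of the E alkene.

Step 7
Reactants: 12 (2E,7R)-1-(tert-butyldimethylsilyloxy)-7-hydroxy-3,7,10-trimethylundeca-2,9-dien-6-one
Product: 13 (2E,7R)-7-acetoxy-1-(tert-butyldimethylsilyloxy)-3,7,10-trimethylundeca-2,9-dien-6-one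
Conditions: Ac2O, DMAP (cat.), Et3N, CH2Cl2, rt
Reagents that add atoms: acetic anhydride CC(=O)OC(C)=O
Why: DMAP-catalysed acylation esterifies the tertiary alcohol, which installs the C10 acetate of the target and removes a hydroxyl group that could misdirect the later epoxidation.

Step 8
Reactants: 13 (2E,7R)-7-acetoxy-1-(tert-butyldimethylsilyloxy)-3,7,10-trimethylundeca-2,9-dien-6-one
Product: 14 (2E,7R)-7-acetoxy-3,7,10-trimethyl-6-oxoundeca-2,9-dienal
Conditions: DDQ, CH2Cl2/pH 7 buffer, rt
Reagents that add atoms: none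
Why: Oxidative desilylation with DDQ (hydride abstraction from the allylic O–CH2 group, then hydrolysis of the silyloxocarbenium ion) gives the enal directly, and the isolated prenyl alkene lacks the oxygen activation needed to react.

Step 9
Reactants: 14 (2E,7R)-7-acetoxy-3,7,10-trimethyl-6-oxoundeca-2,9-dienal
Product: 16 (1S)-1-{(2R,3R)-3-[(4R)-4-acetoxy-4,7-dimethyl-3-oxooct-6-enyl]-3-methyloxiran-2-yl}prop-2-en-1-ol, via vinylzinc alkoxide 15 (not isolated)
Conditions: (CH2=CH)2Zn, (−)-MIB (cat.), toluene, −30 °C; then Ti(OiPr)4 (cat.), t-BuOOH, 0 °C; then H2O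
Reagents that add atoms: divinylzinc C=C[Zn]C=C; tert-butyl hydroperoxide CC(C)(C)OO
Why: Amino alcohol-catalysed enantioselective vinylzinc addition sets C6 as S under catalyst control, and the alkoxide-directed titanium/hydroperoxide epoxidation of 15 then attacks only the electron-rich allylic C4=C5 alkene on the face fixed by A(1,3) strain between the C15 methyl group and C6 (threo), which sets C4 and C5 as R,R.

Step 10
Reactants: 16 (1S)-1-{(2R,3R)-3-[(4R)-4-acetoxy-4,7-dimethyl-3-oxooct-6-enyl]-3-methyloxiran-2-yl}prop-2-en-1-ol; 17 2-(bromomethyl)acrylic acid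
Product: 18 2-(bromomethyl)acrylate ester of 16 at the C6 oxygen (4R,5R,6S,10R)
Conditions: DCC, DMAP (cat.), CH2Cl2, −10 °C
Reagents that add atoms: none
Why: Steglich esterification acylates the C6 hydroxyl at oxygen, so its configuration is retained and the neutral conditions spare epoxide and allylic bromide.

Step 11
Reactants: 18 2-(bromomethyl)acrylate ester of 16
Product: 19 (5S)-3-(bromomethyl)-5-{(2R,3R)-3-[(4R)-4-acetoxy-4,7-dimethyl-3-oxooct-6-enyl]-3-methyloxiran-2-yl}furan-2(5H)-one
Conditions: Grubbs second-generation catalyst (cat.), CH2Cl2, 40 °C, dilute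
Reagents that add atoms: none
Why: Ring-closing metathesis joins the vinyl group and the acrylate alkene to the five-membered butenolide (C7=C11) with loss of ethene, the trisubstituted prenyl alkene being too hindered to compete with five-ring closure.

Step 12
Reactants: 19 (5S)-3-(bromomethyl)-5-{(2R,3R)-3-[(4R)-4-acetoxy-4,7-dimethyl-3-oxooct-6-enyl]-3-methyloxiran-2-yl}furan-2(5H)-one
Product: 20 (5S)-3-(bromomethyl)-5-{(2R,3R)-3-[(4R)-4-acetoxy-4-methyl-3,6-dioxohexyl]-3-methyloxiran-2-yl}furan-2(5H)-one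
Conditions: O3, pyridine, CH2Cl2, −78 °C
Reagents that add atoms: ozone [O-][O+]=O
Why: Ozonolysis is chemoselective because the electron-rich trisubstituted alkene reacts much faster than the electron-poor butenolide alkene, and pyridine-promoted breakdown of the carbonyl oxide avoids a nucleophilic reductant that would attack the allylic bromide.

Step 13
Reactants: 20 (5S)-3-(bromomethyl)-5-{(2R,3R)-3-[(4R)-4-acetoxy-4-methyl-3,6-dioxohexyl]-3-methyloxiran-2-yl}furan-2(5H)-one
Product: 22 (4R,5R,6S,7R,8S,10R)-10-acetoxy-4,5-epoxy-8-hydroxy-1-oxogermacr-11(13)-en-12,6-olide, via allylchromium(III) species 21 (not isolated)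
Conditions: CrCl2 (excess), THF–DMF, rt, slow addition of 20 (high dilution); then H2O
Reagents that add atoms: none
Why: Two equivalents of chromium(II) reduce the allylic C13–Br bond of 20 to allylchromium(III) 21, which adds through its γ-carbon C7 to the C8 aldehyde in a closed six-membered chair transition state (SE2′), so that the alkene moves from C7=C11 to C11=C13. The closest known reaction type is the Nozaki–Hiyama (Barbier-type) carbonyl allylation, known for 3-(bromomethyl)butenolides with external aldehydes and, intramolecularly, for ten-membered carbocycles that carry an epoxide. Only one ring closes: the ten-membered carbocycle C8–C9–C10–C1–C2–C3–C4–C5–C6–C7, by exo-trig attack of C7 on the aldehyde carbon, while the epoxide and the lactone ring are spectators. C7 (R, transient) is controlled by C6, because the aldehyde must approach the planar lactone on the face opposite to the C5 substituent, which gives the trans ring fusion, and C8 (S) follows from the ring-fixed E-type geometry of the allyl unit (C6 trans to C13) with C9 equatorial in the chair (anti relation of C6 and O8). The step needs aldehyde over C1 ketone selectivity, which organochromium reagents show and the quaternary C10 reinforces, and reduction of C–Br in preference to the acetate, the α-acetoxy ketone and the epoxide, which the much weaker allylic C–Br bond secures. Slow addition at high dilution, the fully substituted C10 and the two rigid small rings in the chain should favour ring closure over oligomerisation.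

Step 14
Reactants: 22 (4R,5R,6S,7R,8S,10R)-10-acetoxy-4,5-epoxy-8-hydroxy-1-oxogermacr-11(13)-en-12,6-olide
Product: 23 (4R,5R,6S,7R,8S,10R)-10-acetoxy-4,5-epoxy-1-oxo-8-propanoyloxygermacr-11(13)-en-12,6-olide
Conditions: (EtCO)2O, DMAP (cat.), pyridine, CH2Cl2, 0 °C to rt
Reagents that add atoms: propionic anhydride CCC(=O)OC(=O)CC
Why: DMAP-catalysed acylation of the only free hydroxyl group installs the C8 propionate with retention at C8.

Step 15
Reactants: 23 (4R,5R,6S,7R,8S,10R)-10-acetoxy-4,5-epoxy-1-oxo-8-propanoyloxygermacr-11(13)-en-12,6-olide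
Product: 24 (4R,5R,6S,8S,10R)-10-acetoxy-13-bromo-4,5-epoxy-1-oxo-8-propanoyloxygermacr-7(11)-en-12,6-olide
Conditions: NBS (1 equiv), visible light, PhCF3, rt
Reagents that add atoms: N-bromosuccinimide O=C1CCC(=O)N1Br
Why: Wohl–Ziegler bromination: C7–H is the only allylic and thus the weakest C–H bond, and the delocalised radical takes up bromine at its unhindered terminus C13, which returns the alkene to the conjugated tetrasubstituted C7=C11 position and removes the auxiliary C7 stereocentre.

Step 16
Reactants: 24 (4R,5R,6S,8S,10R)-10-acetoxy-13-bromo-4,5-epoxy-1-oxo-8-propanoyloxygermacr-7(11)-en-12,6-olide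
Product: 25 (4R,5R,6S,8S,10R)-10,13-diacetoxy-4,5-epoxy-1-oxo-8-propanoyloxygermacr-7(11)-en-12,6-olide (CNP0285168.1)
Conditions: AgOAc, MeCN, rt, dark
Reagents that add atoms: silver acetate CC(=O)[O-].[Ag+]
Why: Silver-assisted SN2 displacement of the primary allylic bromide by acetate completes the C13 acetate under conditions too mild to enolise C6 or open the epoxide.

Compound list
1 | 3-methylbut-2-en-1-ol (prenol) | CC(C)=CCO | starting material
2 | tert-butyl(dimethyl)(3-methylbut-2-enyloxy)silane | CC(C)=CCO[Si](C)(C)C(C)(C)C | intermediate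
3 | (E)-4-(tert-butyldimethylsilyloxy)-2-methylbut-2-en-1-ol | OC/C(C)=C/CO[Si](C)(C)C(C)(C)C | intermediate
4 | (E)-1-bromo-4-(tert-butyldimethylsilyloxy)-2-methylbut-2-ene | BrC/C(C)=C/CO[Si](C)(C)C(C)(C)C | intermediate
5 | (2S,5S)-2-tert-butyl-5-methyl-1,3-dioxolan-4-one | C[C@@H]1O[C@H](C(C)(C)C)OC1=O | starting material
6 | 1-bromo-3-methylbut-2-ene (prenyl bromide) | CC(C)=CCBr | starting material
7 | lithium (2S)-2-tert-butyl-5-methyl-1,3-dioxol-4-olate (enolate of 5) | CC1=C([O-])O[C@@H](C(C)(C)C)O1.[Li+] | intermediate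
8 | (2S,5R)-2-tert-butyl-5-methyl-5-(3-methylbut-2-enyl)-1,3-dioxolan-4-one | CC(C)=CC[C@@]1(C)O[C@H](C(C)(C)C)OC1=O | intermediate
9 | lithium (2S,5R)-2-tert-butyl-4,5-dimethyl-5-(3-methylbut-2-enyl)-1,3-dioxolan-4-olate (configuration at C4 of the ring open) | CC(C)=CC[C@@]1(C)O[C@H](C(C)(C)C)OC1(C)[O-].[Li+] | intermediate
10 | (3R)-3-hydroxy-3,6-dimethylhept-5-en-2-one | CC(C)=CC[C@@](C)(O)C(C)=O | intermediate
11 | dilithium alkoxide-enolate of 10 | CC(C)=CC[C@@](C)([O-])C(=C)[O-].[Li+].[Li+] | intermediate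
12 | (2E,7R)-1-(tert-butyldimethylsilyloxy)-7-hydroxy-3,7,10-trimethylundeca-2,9-dien-6-one | CC(C)=CC[C@@](C)(O)C(=O)CC/C(C)=C/CO[Si](C)(C)C(C)(C)C | intermediate
13 | (2E,7R)-7-acetoxy-1-(tert-butyldimethylsilyloxy)-3,7,10-trimethylundeca-2,9-dien-6-one | CC(C)=CC[C@@](C)(OC(C)=O)C(=O)CC/C(C)=C/CO[Si](C)(C)C(C)(C)C | intermediate
14 | (2E,7R)-7-acetoxy-3,7,10-trimethyl-6-oxoundeca-2,9-dienal | CC(C)=CC[C@@](C)(OC(C)=O)C(=O)CC/C(C)=C/C=O | intermediate
15 | vinylzinc alkoxide of (3S,4E,9R)-9-acetoxy-3-hydroxy-5,9,12-trimethyltrideca-1,4,11-trien-8-one | CC(C)=CC[C@@](C)(OC(C)=O)C(=O)CC/C(C)=C/[C@@H](O[Zn]C=C)C=C | intermediate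
16 | (1S)-1-{(2R,3R)-3-[(4R)-4-acetoxy-4,7-dimethyl-3-oxooct-6-enyl]-3-methyloxiran-2-yl}prop-2-en-1-ol | CC(C)=CC[C@@](C)(OC(C)=O)C(=O)CC[C@@]1(C)O[C@@H]1[C@@H](O)C=C | intermediate
17 | 2-(bromomethyl)acrylic acid | OC(=O)C(=C)CBr | starting material
18 | 2-(bromomethyl)acrylate ester of 16 (4R,5R,6S,10R) | CC(C)=CC[C@@](C)(OC(C)=O)C(=O)CC[C@@]1(C)O[C@@H]1[C@@H](OC(=O)C(=C)CBr)C=C | intermediate
19 | (5S)-3-(bromomethyl)-5-{(2R,3R)-3-[(4R)-4-acetoxy-4,7-dimethyl-3-oxooct-6-enyl]-3-methyloxiran-2-yl}furan-2(5H)-one | CC(C)=CC[C@@](C)(OC(C)=O)C(=O)CC[C@@]1(C)O[C@@H]1[C@H]2OC(=O)C(CBr)=C2 | intermediate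
20 | (5S)-3-(bromomethyl)-5-{(2R,3R)-3-[(4R)-4-acetoxy-4-methyl-3,6-dioxohexyl]-3-methyloxiran-2-yl}furan-2(5H)-one | O=CC[C@@](C)(OC(C)=O)C(=O)CC[C@@]1(C)O[C@@H]1[C@H]2OC(=O)C(CBr)=C2 | intermediate
21 | allylchromium(III) dichloride derived from 20 (chromium on C13) | O=CC[C@@](C)(OC(C)=O)C(=O)CC[C@@]1(C)O[C@@H]1[C@H]2OC(=O)C(C[Cr](Cl)Cl)=C2 | intermediate
22 | (4R,5R,6S,7R,8S,10R)-10-acetoxy-4,5-epoxy-8-hydroxy-1-oxogermacr-11(13)-en-12,6-olide | O[C@H]1C[C@@](C)(OC(C)=O)C(=O)CC[C@@]2(C)O[C@@H]2[C@H]2OC(=O)C(=C)[C@H]12 | intermediate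
23 | (4R,5R,6S,7R,8S,10R)-10-acetoxy-4,5-epoxy-1-oxo-8-propanoyloxygermacr-11(13)-en-12,6-olide | CCC(=O)O[C@H]1C[C@@](C)(OC(C)=O)C(=O)CC[C@@]2(C)O[C@@H]2[C@H]2OC(=O)C(=C)[C@H]12 | intermediate
24 | (4R,5R,6S,8S,10R)-10-acetoxy-13-bromo-4,5-epoxy-1-oxo-8-propanoyloxygermacr-7(11)-en-12,6-olide | CCC(=O)O[C@H]1C[C@@](C)(OC(C)=O)C(=O)CC[C@@]2(C)O[C@@H]2[C@H]2OC(=O)C(CBr)=C12 | intermediate
25 | (4R,5R,6S,8S,10R)-10,13-diacetoxy-4,5-epoxy-1-oxo-8-propanoyloxygermacr-7(11)-en-12,6-olide (CNP0285168.1) | CCC(=O)O[C@H]1C[C@@](C)(OC(C)=O)C(=O)CC[C@@]2(C)O[C@@H]2[C@H]2OC(=O)C(COC(C)=O)=C12 | target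

Total step count: 16
Longest linear sequence: 14 steps (steps 1–3, then 6–16)

Steps most likely to fail

Step 13 (key step). Protonation of the allylchromium species, oligomerisation, or loss of acetic acid from the β-acetoxy aldehyde may outrun ring closure. The fallback replaces the low-valent metal by a thermal allylboration. Setting out from 19, palladium-catalysed borylation with bis(pinacolato)diboron should give the primary allylboronate F1. Ozonolysis as in step 12 would give the aldehyde boronate F2. On warming in dilute toluene, F2 should close the same C7–C8 bond through a closed chair to give the cyclic borate F3. Mild hydrolysis of F3 comes back to the route at 22.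

Step 15. Hydrogen abstraction at other sites, over-bromination, or opening of the epoxide by hydrogen bromide may erode the step. The fallback uses no radicals. Setting out from 23, osmium-catalysed dihydroxylation (OsO4 cat., NMO) of the exocyclic alkene from the face opposite to C8 should give the 11,13-diol F4. Selective acetylation of its primary hydroxyl gives the hydroxy acetate F5. Syn dehydration with Burgess reagent (the C11 hydroxyl and H7 are cis) comes back to the route at 25.

Step 9. Poor enantiofacial control in the vinyl transfer, or poor facial selectivity in the one-pot epoxidation, may lower the stereochemical purity at C4–C6. The fallback works by resolution. Setting out from 14, vinylmagnesium bromide at −78 °C adds to the aldehyde only and gives the C6-epimeric dienols F6. A Sharpless epoxidation with D-(−)-diisopropyl tartrate and a deficit of hydroperoxide consumes the 6R epimer as the erythro epoxy alcohol F7 and leaves the 6S dienol F8. After separation, vanadium-catalysed hydroxyl-directed epoxidation of F8 (VO(acac)2, t-BuOOH, threo by A(1,3) strain) comes back to the route at 16.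

Further compounds
F1 | step 13 | (5S)-3-[(pinacolatoboryl)methyl] analogue of 19 (primary allylboronate) | CC(C)=CC[C@@](C)(OC(C)=O)C(=O)CC[C@@]1(C)O[C@@H]1[C@H]2OC(=O)C(CB3OC(C)(C)C(C)(C)O3)=C2
F2 | step 13 | (5S)-3-[(pinacolatoboryl)methyl] analogue of 20 (aldehyde boronate) | O=CC[C@@](C)(OC(C)=O)C(=O)CC[C@@]1(C)O[C@@H]1[C@H]2OC(=O)C(CB3OC(C)(C)C(C)(C)O3)=C2
F3 | step 13 | O8-pinacolboryl ester of 22 (cyclic borate) | CC1(C)OB(OC1(C)C)O[C@H]2C[C@@](C)(OC(C)=O)C(=O)CC[C@@]3(C)O[C@@H]3[C@H]3OC(=O)C(=C)[C@H]23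
F4 | step 15 | (4R,5R,6S,7R,8S,10R,11R)-10-acetoxy-4,5-epoxy-11,13-dihydroxy-1-oxo-8-propanoyloxygermacran-12,6-olide | CCC(=O)O[C@H]1C[C@@](C)(OC(C)=O)C(=O)CC[C@@]2(C)O[C@@H]2[C@H]2OC(=O)[C@](O)(CO)[C@H]12
F5 | step 15 | (4R,5R,6S,7R,8S,10R,11R)-10,13-diacetoxy-4,5-epoxy-11-hydroxy-1-oxo-8-propanoyloxygermacran-12,6-olide | CCC(=O)O[C@H]1C[C@@](C)(OC(C)=O)C(=O)CC[C@@]2(C)O[C@@H]2[C@H]2OC(=O)[C@](O)(COC(C)=O)[C@H]12
F6 | step 9 | (4E,9R)-9-acetoxy-3-hydroxy-5,9,12-trimethyltrideca-1,4,11-trien-8-one, both C3 (germacrane C6) epimers | CC(C)=CC[C@@](C)(OC(C)=O)C(=O)CC/C(C)=C/C(O)C=C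
F7 | step 9 | (1R)-1-{(2R,3R)-3-[(4R)-4-acetoxy-4,7-dimethyl-3-oxooct-6-enyl]-3-methyloxiran-2-yl}prop-2-en-1-ol (erythro, 6R) | CC(C)=CC[C@@](C)(OC(C)=O)C(=O)CC[C@@]1(C)O[C@@H]1[C@H](O)C=C
F8 | step 9 | (3S,4E,9R)-9-acetoxy-3-hydroxy-5,9,12-trimethyltrideca-1,4,11-trien-8-one (6S dienol) | CC(C)=CC[C@@](C)(OC(C)=O)C(=O)CC/C(C)=C/[C@@H](O)C=C
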